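## Retrosynthetic overview

1. The target is the (2S,2′S) dimer of 7-hydroxy-5-methoxyflavan, joined by a CH2 group from C6 of one unit to C8 of the other.
2. Putting back a C3=C4 double bond and a 3-formyl group on each pyran leads to a bis(2-phenyl-2H-chromene-3-carbaldehyde).
3. Key disconnection: both pyran rings are cut at once (O1–C2 and C3–C4 in each), giving a methylene-bridged bis-salicylaldehyde and two cinnamaldehydes; a chiral amine catalyst sets both C2 centres during ring formation.
4. The bridge is cut at CH2–aryl: an aryllithium (made between two OMOM groups of a masked 2,4-bis(MOM-oxy)-6-methoxybenzaldehyde) adds to a symmetric 2-methoxy-4,6-bis(MOM-oxy)isophthalaldehyde, so directed metalation and symmetry fix the unsymmetrical link.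
5. Ring order: both benzene rings are bought; the two pyran rings are formed together, late, and nothing else is cyclised.

Assumption: compounds 1 and 3 are bought as catalogue compounds (each is otherwise one Vilsmeier formylation from 3,5-dihydroxyanisole or phloroglucinol); the step count starts from them.

## Route

Step 1
Reactants: 1 2,4-dihydroxy-6-methoxybenzaldehyde
Product: 2 6-methoxy-2,4-bis(methoxymethoxy)benzaldehyde
Conditions: NaH, MOMCl, DMF, 0 °C to rt
Reagents that add atoms: chloromethyl methyl ether (MOMCl), COCCl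
Why: Williamson-type O-alkylation of both phenoxides (NaH is needed for the chelated 2-OH); MOM is chosen because it is a strong ortho-directing group for step 4 and is removed by acid in step 5.

Step 2
Reactants: 3 2,4,6-trihydroxybenzene-1,3-dicarbaldehyde
Product: 4 2-hydroxy-4,6-bis(methoxymethoxy)benzene-1,3-dicarbaldehyde
Conditions: MOMCl (2.1 equiv), K2CO3, acetone, 0 °C to rt
Reagents that add atoms: chloromethyl methyl ether (MOMCl), COCCl
Why: Selective O-alkylation of the two more acidic, less hindered phenols (each para to a formyl group), leaving the OH flanked by both formyl groups chelated and untouched, as in the standard 4,6-bis-protection of acylphloroglucinols.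

Step 3
Reactants: 4 2-hydroxy-4,6-bis(methoxymethoxy)benzene-1,3-dicarbaldehyde
Product: 5 2-methoxy-4,6-bis(methoxymethoxy)benzene-1,3-dicarbaldehyde
Conditions: MeI, K2CO3, DMF, 40 °C
Reagents that add atoms: iodomethane, CI
Why: Williamson O-methylation of the remaining chelated phenol, which places the OMe between the two formyl carbons, i.e. between the future bridge carbon and the future C4 of the 6-linked unit.

Step 4
Reactants: 2 6-methoxy-2,4-bis(methoxymethoxy)benzaldehyde; 5 2-methoxy-4,6-bis(methoxymethoxy)benzene-1,3-dicarbaldehyde (1.5 equiv)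
Product: 9 3-{[3-formyl-2-methoxy-4,6-bis(methoxymethoxy)phenyl](hydroxy)methyl}-6-methoxy-2,4-bis(methoxymethoxy)benzaldehyde (racemic carbinol), via lithium α-amino alkoxide 6 (not isolated), via aryllithium 7 (not isolated), via dilithium adduct 8 (not isolated)
Conditions: LiN(Me)CH2CH2NMe2 (from the amine + n-BuLi), THF, −20 °C; n-BuLi, −20 to 0 °C; cannulate into 5, THF, −78 °C; aq. NH4Cl
Reagents that add atoms: none
Why: Directed ortho-metalation with in-situ aldehyde protection (Comins α-amino alkoxide): the masked aldehyde has no free ortho position, so n-BuLi removes the only C–H flanked by two OMOM groups, and the aryllithium adds once to the symmetric dialdehyde 5 used in excess (either CHO gives the same product), which fixes the bridge position on both rings without relying on electrophilic-substitution selectivity; the new carbinol centre is racemic and is erased in step 5.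

Step 5
Reactants: 9 3-{[3-formyl-2-methoxy-4,6-bis(methoxymethoxy)phenyl](hydroxy)methyl}-6-methoxy-2,4-bis(methoxymethoxy)benzaldehyde
Product: 11 3-[(3-formyl-4,6-dihydroxy-2-methoxyphenyl)methyl]-2,4-dihydroxy-6-methoxybenzaldehyde, via tetra-MOM diarylmethane 10 (not isolated)
Conditions: Et3SiH (1.2 equiv), TFA, CH2Cl2, −40 °C; then HCl, MeOH, 40 °C
Reagents that add atoms: none
Why: Ionic hydrogenation: TFA ionises the doubly benzylic carbinol to a cation stabilised by six ortho/para oxygen donors, which Et3SiH reduces at −40 °C (the two aldehydes are meta to the cationic carbon and should survive 1.2 equiv of silane at low temperature), and acid methanolysis then removes the four MOM acetals.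

Step 6
Reactants: 11 3-[(3-formyl-4,6-dihydroxy-2-methoxyphenyl)methyl]-2,4-dihydroxy-6-methoxybenzaldehyde; 12 (E)-cinnamaldehyde (3 equiv)
Product: 13 (2R)-8-{[(2R)-3-formyl-7-hydroxy-5-methoxy-2-phenyl-2H-chromen-6-yl]methyl}-7-hydroxy-5-methoxy-2-phenyl-2H-chromene-3-carbaldehyde
Conditions: (S)-2-[diphenyl(trimethylsilyloxy)methyl]pyrrolidine (40 mol %), 2-nitrobenzoic acid (40 mol %), 4 Å MS, ClCH2CH2Cl, rt
Reagents that add atoms: none
Why: Two-fold aminocatalytic domino oxa-Michael/aldol condensation (iminium then enamine activation): in each salicylaldehyde unit the only OH ortho to CHO (the other ortho position carries OMe) adds to the β-carbon of the cinnamaldehyde iminium from the face not shielded by the CPh2OTMS group of the (S)-catalyst, the enamine closes onto the aryl aldehyde and water is lost, so both pyran rings and both C2 centres are formed in one operation under catalyst control (R,R here by the standard shielding model, which is the same spatial sense as 2S in the flavan), and two independent catalyst-controlled events raise the ee of the major isomer while the minor (R,S)/(S,R) diastereomers are removed by chromatography.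

Step 7
Reactants: 13 (2R,2′R)-bis(2-phenyl-2H-chromene-3-carbaldehyde)
Product: 14 (2S)-8-{[(2S)-3-formyl-7-hydroxy-5-methoxy-2-phenyl-3,4-dihydro-2H-chromen-6-yl]methyl}-7-hydroxy-5-methoxy-2-phenyl-3,4-dihydro-2H-chromene-3-carbaldehyde (mixture of C3 epimers)
Conditions: H2 (1 atm), 10% Pd/C, EtOAc, rt
Reagents that add atoms: none
Why: Heterogeneous catalytic hydrogenation of the conjugated C3=C4 bonds; the new C3 centres are uncontrolled (mainly 2,3-cis) and irrelevant because they are removed in step 8, C2 is untouched (the descriptor changes from R to S only because the CIP ranking of C3 changes), and hydrogenation avoids the enolate that a hydride conjugate reduction would form and that could expel the β-aryloxy group.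

Step 8
Reactants: 14 (2S,2′S)-bis(3-formylflavan)
Product: 15 (2S)-6-{[(2S)-7-hydroxy-5-methoxy-2-phenyl-3,4-dihydro-2H-chromen-8-yl]methyl}-5-methoxy-2-phenyl-3,4-dihydro-2H-chromen-7-ol
Conditions: RhCl(PPh3)3 (2.3 equiv), PhMe, 100 °C
Reagents that add atoms: none
Why: Tsuji–Wilkinson decarbonylation (Rh insertion into the aldehyde C–H, CO de-insertion, C–H reductive elimination) replaces each CHO by H without touching C2, leaving both flavan centres S.

## Compound list

1 | 2,4-dihydroxy-6-methoxybenzaldehyde | COc1cc(O)cc(O)c1C=O | starting material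
2 | 6-methoxy-2,4-bis(methoxymethoxy)benzaldehyde | COc1cc(OCOC)cc(OCOC)c1C=O | intermediate
3 | 2,4,6-trihydroxybenzene-1,3-dicarbaldehyde (2,4-diformylphloroglucinol) | O=Cc1c(O)cc(O)c(C=O)c1O | starting material
4 | 2-hydroxy-4,6-bis(methoxymethoxy)benzene-1,3-dicarbaldehyde | O=Cc1c(OCOC)cc(OCOC)c(C=O)c1O | intermediate
5 | 2-methoxy-4,6-bis(methoxymethoxy)benzene-1,3-dicarbaldehyde | O=Cc1c(OCOC)cc(OCOC)c(C=O)c1OC | intermediate
6 | lithium α-amino alkoxide of 2 (CHO masked as CH(OLi)N(Me)CH2CH2NMe2) | COc1cc(OCOC)cc(OCOC)c1C(O[Li])N(C)CCN(C)C | intermediate (not isolated)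
7 | aryllithium: 6 lithiated at the ring carbon between the two OMOM groups | COc1cc(OCOC)c([Li])c(OCOC)c1C(O[Li])N(C)CCN(C)C | intermediate (not isolated)
8 | dilithium adduct of 7 with one CHO of 5 (benzhydryl alkoxide, ring-A aldehyde still masked) | COc1cc(OCOC)c(C(O[Li])c2c(OCOC)cc(OCOC)c(C=O)c2OC)c(OCOC)c1C(O[Li])N(C)CCN(C)C | intermediate (not isolated)
9 | 3-{[3-formyl-2-methoxy-4,6-bis(methoxymethoxy)phenyl](hydroxy)methyl}-6-methoxy-2,4-bis(methoxymethoxy)benzaldehyde (racemic) | COc1cc(OCOC)c(C(O)c2c(OCOC)cc(OCOC)c(C=O)c2OC)c(OCOC)c1C=O | intermediate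
10 | 3-{[3-formyl-2-methoxy-4,6-bis(methoxymethoxy)phenyl]methyl}-6-methoxy-2,4-bis(methoxymethoxy)benzaldehyde | COc1cc(OCOC)c(Cc2c(OCOC)cc(OCOC)c(C=O)c2OC)c(OCOC)c1C=O | intermediate (not isolated)
11 | 3-[(3-formyl-4,6-dihydroxy-2-methoxyphenyl)methyl]-2,4-dihydroxy-6-methoxybenzaldehyde | COc1cc(O)c(Cc2c(O)cc(O)c(C=O)c2OC)c(O)c1C=O | intermediate
12 | (E)-cinnamaldehyde | O=C/C=C/c1ccccc1 | starting material
13 | (2R)-8-{[(2R)-3-formyl-7-hydroxy-5-methoxy-2-phenyl-2H-chromen-6-yl]methyl}-7-hydroxy-5-methoxy-2-phenyl-2H-chromene-3-carbaldehyde | COc1cc(O)c(Cc2c(O)cc3O[C@H](c4ccccc4)C(C=O)=Cc3c2OC)c2O[C@H](c3ccccc3)C(C=O)=Cc12 | intermediate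
14 | (2S,2′S)-bis(3-formylflavan): 15 carrying CHO at C3 of each pyran ring, C3 epimer mixture | COc1cc(O)c(Cc2c(O)cc3O[C@H](c4ccccc4)C(C=O)Cc3c2OC)c2O[C@H](c3ccccc3)C(C=O)Cc12 | intermediate
15 | (2S)-6-{[(2S)-7-hydroxy-5-methoxy-2-phenyl-3,4-dihydro-2H-chromen-8-yl]methyl}-5-methoxy-2-phenyl-3,4-dihydro-2H-chromen-7-ol | COc1cc(O)c(Cc2c(O)cc3c(c2OC)CC[C@@H](c2ccccc2)O3)c2c1CC[C@@H](c1ccccc1)O2 | target

## Step count and risks

Total steps: 8. Longest linear sequence: 7 (3 → 4 → 5 → 9 → 11 → 13 → 14 → 15).

**Step 6 (most likely to fail).** The aldehydes are very electron-rich and di-ortho-substituted, so the aldol closure may be slow. The free para-phenols and the nucleophilic ring carbons could also add to the iminium ion, and the ee on this substrate is untested. The fallback sets out from 10 (isolated after the first stage of step 5) and comes back at 15. Two-fold Claisen–Schmidt condensation of 10 with acetophenone (KOH, EtOH) gives the tetra-MOM bis-enone F1. H2 over Pd/C saturates both C=C bonds to the tetra-MOM bis-ketone F2. p-TsOH in MeOH removes the MOM groups to give the tetraphenol bis-ketone F3 (not isolated), and heating in toluene cyclodehydrates both hydroxy-ketones to the bis(2-phenyl-4H-chromene) F4. Ir–phosphinooxazoline-catalysed asymmetric hydrogenation (H2 50 bar, CH2Cl2) of both enol-ether double bonds, a reaction type established for 2-aryl-4H-chromenes, then sets both C2 centres and gives 15; the catalyst enantiomer is chosen on the model 2-phenyl-4H-chromene.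

**Step 4.** Lithiation of the masked aldehyde may be incomplete, or the hindered aryllithium may add poorly or twice. The fallback sets out from 5 and comes back at 11. Commercial 3,5-dihydroxyanisole is bis-MOM-protected to 1-methoxy-3,5-bis(methoxymethoxy)benzene F5. n-BuLi (THF, 0 °C) lithiates it between the two OMOM groups to [4-methoxy-2,6-bis(methoxymethoxy)phenyl]lithium F6, which adds to 5 to give the mono-aldehyde carbinol F7. Et3SiH/TFA gives the tetra-MOM mono-aldehyde diarylmethane F8 (not isolated), and HCl/MeOH gives 3-[(2,6-dihydroxy-4-methoxyphenyl)methyl]-4,6-dihydroxy-2-methoxybenzaldehyde F9. Vilsmeier–Haack formylation (POCl3, DMF, MeCN, 0 °C, then water) enters the only ring without an acyl group, at one of its two equivalent positions, and gives 11.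

**Step 8.** The β-aryloxy aldehyde may ring-open and re-close at 100 °C (retro-oxa-Michael), eroding C2, and the step needs stoichiometric rhodium. The fallback sets out from 14 and comes back at 15, removing the carbon as CO2 by radical chemistry at room temperature. Pinnick oxidation (NaClO2, NaH2PO4, 2-methyl-2-butene, t-BuOH/H2O) gives the bis-carboxylic acid F10. N-hydroxypyridine-2-thione and DCC (CH2Cl2, dark) convert it into the bis Barton ester F11, and visible-light photolysis with t-BuSH at rt gives 15.

## Further compounds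

F1 | step 6 | tetra-MOM bis-enone: 10 with each CHO converted into (E)-CH=CH–C(=O)Ph | COc1cc(OCOC)c(Cc2c(OCOC)cc(OCOC)c(/C=C/C(=O)c3ccccc3)c2OC)c(OCOC)c1/C=C/C(=O)c1ccccc1
F2 | step 6 | tetra-MOM bis-ketone: 10 with each CHO converted into CH2CH2C(=O)Ph | COc1cc(OCOC)c(Cc2c(OCOC)cc(OCOC)c(CCC(=O)c3ccccc3)c2OC)c(OCOC)c1CCC(=O)c1ccccc1
F3 | step 6 | tetraphenol bis-ketone: F2 without the four MOM groups | COc1cc(O)c(Cc2c(O)cc(O)c(CCC(=O)c3ccccc3)c2OC)c(O)c1CCC(=O)c1ccccc1
F4 | step 6 | 6-[(7-hydroxy-5-methoxy-2-phenyl-4H-chromen-8-yl)methyl]-5-methoxy-2-phenyl-4H-chromen-7-ol | COc1cc(O)c(Cc2c(O)cc3OC(c4ccccc4)=CCc3c2OC)c2OC(c3ccccc3)=CCc12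
F5 | step 4 | 1-methoxy-3,5-bis(methoxymethoxy)benzene | COc1cc(OCOC)cc(OCOC)c1
F6 | step 4 | [4-methoxy-2,6-bis(methoxymethoxy)phenyl]lithium | COc1cc(OCOC)c([Li])c(OCOC)c1
F7 | step 4 | 3-{hydroxy[4-methoxy-2,6-bis(methoxymethoxy)phenyl]methyl}-2-methoxy-4,6-bis(methoxymethoxy)benzaldehyde (racemic) | COc1cc(OCOC)c(C(O)c2c(OCOC)cc(OCOC)c(C=O)c2OC)c(OCOC)c1
F8 | step 4 | 2-methoxy-3-{[4-methoxy-2,6-bis(methoxymethoxy)phenyl]methyl}-4,6-bis(methoxymethoxy)benzaldehyde | COc1cc(OCOC)c(Cc2c(OCOC)cc(OCOC)c(C=O)c2OC)c(OCOC)c1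
F9 | step 4 | 3-[(2,6-dihydroxy-4-methoxyphenyl)methyl]-4,6-dihydroxy-2-methoxybenzaldehyde | COc1cc(O)c(Cc2c(O)cc(O)c(C=O)c2OC)c(O)c1
F10 | step 8 | (2S,2′S) bis-carboxylic acid: 14 with each CHO oxidised to CO2H, C3 epimer mixture | COc1cc(O)c(Cc2c(O)cc3O[C@H](c4ccccc4)C(C(=O)O)Cc3c2OC)c2O[C@H](c3ccccc3)C(C(=O)O)Cc12
F11 | step 8 | bis Barton ester: F10 with each CO2H as its 2-thioxopyridin-1(2H)-yl ester | COc1cc(O)c(Cc2c(O)cc3O[C@H](c4ccccc4)C(C(=O)On4ccccc4=S)Cc3c2OC)c2O[C@H](c3ccccc3)C(C(=O)On3ccccc3=S)Cc12
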